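3 questions are put to this flask; they stand below with the runs so far.

| flask | Gy | Ek | remark | time |
|---|---|---|---|---|
| birch | 0.20 M | 1 equiv | run made earlier |  |
| maple | 0.80 M | 1 equiv | run made earlier |  |
| elm | 0.40 M | 2 equiv | run made earlier |  |
| flask | 0.40 M | 1.00 equiv |  | 6.0 h |

| run | time / h | Wa / % |
|---|---|---|
| birch | 1.33 | 4.7 |
| birch | 2.50 | 8.6 |
| birch | 4.00 | 10.1 |
| birch | 5.00 | 11.6 |
| maple | 1.33 | 12.4 |
| maple | 2.50 | 13.3 |
| maple | 4.00 | 13.2 |
| maple | 5.00 | 13.5 |
| elm | 0.417 | 8.0 |
| elm | 0.833 | 11.6 |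
| elm | 2.00 | 13.2 |
| elm | 5.00 | 11.3 |

(each reading ± 0.3 percentage points)

- for Aj the Uv is counted in
- as a solid, counted per litre of solution: Uv
- what was read earlier has a scatter of 0.3 percentage points, one standard deviation
- on the list of suspects stand: Uv <-> Aj; Gy <-> Ju; Ek + Wa -> Lx + Aj; Gy + Ek -> Qi + Aj; Ek + Qi -> Wa + Aj

- equivalents of Ek to Gy, everything else as given, that leave most Wa at 6.0 h
- the amount of Wa then, in percent of the Gy charged
- the amount of Wa with the amounts as given

What clock does Wa run on? Both listed steps that touch Wa pair a dissolved partner with Ek, so at equal equivalents I reckon on the dose, the starting [Gy] multiplied by the elapsed time; for this flask it is 2.40 M·h.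

Does the dose line up the runs? Birch at 1.00 M·h reads 11.6%, and maple at 1.06 M·h reads 12.4%: close, with maple slightly ahead in dose.

And the weak spot? Gy <-> Ju and Uv <-> Aj do not run on this clock, so the dose remains a rule read from the runs.

What does it give? Maple reads 13.3% at 2.00 M·h and 13.2% at 3.20 M·h. This flask's dose lies between them, so I commit to 13.2%, with Ek as limiting reagent.

And the equivalents? The dose gives no number for them. Elm, at 2 equiv, reads 13.2% at 2.00 h and 11.3% at 5.00 h, so I look for the top between 1.00 equiv and 2 equiv.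

The forecast says 13.4%, a little above mine, because “it should sit on that plateau”, and puts the best at 1.15 equiv with 14%.

The flask gives 13.0%, and its best is 13.3% at 1.18 equiv. At ten times the dose, 24.0 M·h, Wa stands at 13.2%. My dose reckoning lay 0.23 percentage points from the flask's value, against a scatter of 0.3 points.

    Uv ⇌ Aj, rate k1*(cs1 - [Aj]) while solid is left; crystals form when [Aj] > cs1 (solubility = 0.200 M, k = 6.10 min⁻¹)
    Gy ⇌ Ju (K = 2.40, k = 0.120 min⁻¹)
    Ek + Wa → Lx + Aj (k = 0.0490 M⁻¹ min⁻¹)
    Gy + Ek → Qi + Aj (k = 0.0380 M⁻¹ min⁻¹)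
    Ek + Qi → Wa + Aj (k = 0.0570 M⁻¹ min⁻¹)

Read the same flask at 1.5 h: its dose is 0.600 M·h, between birch's 0.500 M·h and 0.800 M·h, and a straight line between those readings gives 9.10%. The computed value is 9.46%.

(The data stem from a simulated flask with made-up constants, and the scatter is random.)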